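**Plan**

1. Labdane numbering: ring A = C1–C5 and C10, ring B = C5–C10, C20 = methyl on C10, C17 = methyl on C8, chain C11–C16, acetate on C15. The target is the cis-fused (5S,8R,9R,10R,13S) isomer, with H5 and C20 on one face (α).
2. Cuts: the acetate O–acyl bond; C8–C17 and C8–O (epoxide of an 8(17)-alkene, itself from the C8 ketone); C9–C11 (aldol with a C11–C16 aldehyde); C9–C10 together with a temporary C1–C9 bond (cyclopropyl ketone back to a diazoketone whose diazo carbon is C9); C5–C6 and C10–C20 on 4,4-dimethylcyclohexenone.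
3. Enabling feature: C9 is bonded to the quaternary C10 on the same face of ring A as the C6 arm of C5. A carbene at C9, tied to C5 through C8–C7–C6, can therefore be added across a C1=C10 double bond of ring A, and reductive cleavage of C1–C9 then leaves the cis-decalin with C20 in place.
4. Forward: ring A is bought. Conjugate addition/methylation and triflate reduction give the monocyclic diene, and Wacker oxidation and diazo transfer give the diazoketone. Ring B and the cyclopropane close in one step and Li/NH3 opens the cyclopropane. The chain is joined by a Mukaiyama aldol, C8 is finished by methylenation, epoxidation and hydride opening, and the acetate is added last.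
5. Stereochemistry: C5 from a Cu-catalysed asymmetric conjugate addition; C10 relayed from C5 by the tether; C9 and C8 by delivery of H2 and of the peracid oxygen to the convex α face of the cis-decalin; C13 from methyl hydrogen (R)-3-methylglutarate.

Key step: step 6

Remark: the TaniaPhos enantiomer in step 1 is taken to be the one that sends the Grignard reagent to the Re face of C3 of the enone; this sense has to be confirmed on the first ketone before material is carried forward.

**Route**

Step 1
Reactants: 1 4,4-dimethylcyclohex-2-en-1-one; 2 but-3-en-1-ylmagnesium bromide (Et2O solution)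
Product: 4 (3R)-3-(but-3-en-1-yl)-2,4,4-trimethylcyclohexan-1-one (C2 epimers), via magnesium enolate 3 (not isolated)
Conditions: CuBr·SMe2 (5 mol%), TaniaPhos (6 mol%), tBuOMe, −75 °C; then MeI (5 equiv), DMPU, −75 → 0 °C
Reagents that add atoms: iodomethane, CI
Why: Copper-catalysed asymmetric conjugate addition of a Grignard reagent to a cyclic enone followed by C-alkylation of the regiodefined magnesium enolate: the Cu–diphosphine complex should deliver the butenyl group to the Re face of C3 (labdane C5, R in 4), and the C2 configuration is irrelevant because that carbon becomes sp2 in step 2.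

Step 2
Reactants: 4 (3R)-3-(but-3-en-1-yl)-2,4,4-trimethylcyclohexan-1-one
Product: 5 (3S)-3-(but-3-en-1-yl)-2,4,4-trimethylcyclohex-1-en-1-yl trifluoromethanesulfonate
Conditions: Tf2O, 2,6-di-tert-butyl-4-methylpyridine, CH2Cl2, 0 °C → rt
Reagents that add atoms: trifluoromethanesulfonic anhydride, O=S(=O)(OS(=O)(=O)C(F)(F)F)C(F)(F)F
Why: Ketone triflation with Tf2O and a hindered pyridine proceeds by proton loss from the O-triflyl oxocarbenium ion and generally favours the more substituted vinyl triflate, here the tetrasubstituted C1=C2 isomer, while the C3 stereocentre is β to the carbonyl and cannot epimerise.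

Step 3
Reactants: 5 (3S)-3-(but-3-en-1-yl)-2,4,4-trimethylcyclohex-1-en-1-yl trifluoromethanesulfonate
Product: 6 (6S)-6-(but-3-en-1-yl)-1,5,5-trimethylcyclohex-1-ene
Conditions: Pd(OAc)2 (5 mol%), PPh3 (10 mol%), HCO2H, Bu3N, DMF, 60 °C
Reagents that add atoms: none
Why: Palladium-catalysed formate reduction of a vinyl triflate (oxidative addition, formate-to-hydride exchange with loss of CO2, reductive elimination) replaces OTf by H without moving the double bond, which is now the C1=C10 alkene of the labdane.

Step 4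
Reactants: 6 (6S)-6-(but-3-en-1-yl)-1,5,5-trimethylcyclohex-1-ene
Product: 7 (S)-4-(2,6,6-trimethylcyclohex-2-en-1-yl)butan-2-one
Conditions: PdCl2 (10 mol%), CuCl (1 equiv), O2 (1 atm), DMF/H2O (7:1), rt
Reagents that add atoms: water, O
Why: Tsuji–Wacker oxidation hydrates the monosubstituted alkene with Markovnikov regiochemistry to the methyl ketone, the hindered trisubstituted ring alkene being inert, while CuCl/O2 reoxidise zerovalent palladium.

Step 5
Reactants: 7 (S)-4-(2,6,6-trimethylcyclohex-2-en-1-yl)butan-2-one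
Product: 9 (S)-1-diazo-4-(2,6,6-trimethylcyclohex-2-en-1-yl)butan-2-one, via trifluoroacetyl diketone 8 (not isolated)
Conditions: LiN(SiMe3)2, THF, −78 °C; CF3CO2CH2CF3; then MsN3, Et3N, H2O (1 equiv), MeCN, rt
Reagents that add atoms: methanesulfonyl azide, CS(=O)(=O)N=[N+]=[N-]
Why: Deacylative Regitz diazo transfer: the kinetic methyl-side lithium enolate is trifluoroacetylated, and the sulfonyl azide then transfers N2 to that activated carbon with loss of the trifluoroacetyl group as a sulfonamide, so the diazo group ends on C9 only.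

Step 6
Reactants: 9 (S)-1-diazo-4-(2,6,6-trimethylcyclohex-2-en-1-yl)butan-2-one
Product: 10 (1R,2R,6S,10S)-1,7,7-trimethyltricyclo[4.4.0.0^{2,10}]decan-3-one (labdane numbering: 1,9-cyclo-8-ketone, 1S,5S,9R,10R)
Conditions: Rh2(OAc)4 (1 mol%), CH2Cl2, rt, slow addition of 9
Reagents that add atoms: none
Why: Rh2(OAc)4 takes N2 from the diazoketone, and the electrophilic rhodium carbenoid at C9 adds in a concerted but asynchronous way across the electron-rich trisubstituted C1=C10 alkene, the well-known intramolecular cyclopropanation of unsaturated diazomethyl ketones to bicyclo[4.1.0]heptan-2-ones. Ring B (C5–C6–C7–C8–C9–C10) closes as a six-membered ketone ring through the C9–C10 bond, exo with respect to the alkene, and the three-membered ring C1–C9–C10 closes through the C9–C1 bond in the same event. C10 is set by C5: the tether C6–C7–C8 lets C9 reach only the alkene face on which C6 stands, so C9 ends cis to C6 on ring A and the C10 methyl cis to H5. C1 and C9 follow from the obligatory cis fusion of the cyclopropane and are both erased later. The step needs chemoselectivity for alkene addition over 1,5 C–H insertion at the allylic C5–H and over carbene dimerisation; the nucleophilic alkene held at six-ring distance and the slow addition of 9 to the catalyst should secure it.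

Step 7
Reactants: 10 (1R,2R,6S,10S)-1,7,7-trimethyltricyclo[4.4.0.0^{2,10}]decan-3-one
Product: 12 trimethyl{[(4aS,8aR)-5,5,8a-trimethyl-3,4,4a,5,6,7,8,8a-octahydronaphthalen-2-yl]oxy}silane, via lithium enolate 11 (not isolated)
Conditions: Li (2.2 equiv), NH3/THF, tBuOH (1.0 equiv), −78 °C; NH3 removed; then TMSCl, Et3N, THF, −78 → 0 °C
Reagents that add atoms: chlorotrimethylsilane, C[Si](C)(C)Cl
Why: Dissolving-metal reduction of a cyclopropyl ketone cleaves the cyclopropane bond that overlaps best with the carbonyl π system, here C1–C9 outside the ketone ring, which leaves C10 quaternary with its methyl cis to H5, C1 as CH2 (protonated by tBuOH) and a regiodefined C8–C9 lithium enolate that is O-silylated.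

Step 8
Reactants: 13 methyl hydrogen (R)-3-methylglutarate [(R)-5-methoxy-3-methyl-5-oxopentanoic acid]
Product: 14 methyl (R)-5-hydroxy-3-methylpentanoate
Conditions: BH3·SMe2, THF, 0 °C → rt; MeOH quench
Reagents that add atoms: none
Why: Borane reduces the carboxylic acid through its acyloxyborane much faster than the methyl ester, so only the acid end (future C15) becomes CH2OH and the stereocentre (future C13) is untouched.

Step 9
Reactants: 14 methyl (R)-5-hydroxy-3-methylpentanoate
Product: 15 methyl (R)-5-[(tert-butyldiphenylsilyl)oxy]-3-methylpentanoate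
Conditions: TBDPSCl, imidazole, CH2Cl2, rt
Reagents that add atoms: tert-butyl(chloro)diphenylsilane, CC(C)(C)[Si](Cl)(c1ccccc1)c1ccccc1
Why: Standard silylation of a primary alcohol; the acid-stable TBDPS ether is chosen to survive BF3·OEt2, the titanium methylenation reagent, mCPBA and LiAlH4.

Step 10
Reactants: 15 methyl (R)-5-[(tert-butyldiphenylsilyl)oxy]-3-methylpentanoate
Product: 16 (R)-5-[(tert-butyldiphenylsilyl)oxy]-3-methylpentanal
Conditions: iBu2AlH (1.05 equiv), CH2Cl2, −78 °C; aq. KNaC4H4O6 (tartrate) work-up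
Reagents that add atoms: none
Why: Partial ester reduction: at −78 °C the tetrahedral aluminium hemiacetal persists and releases the aldehyde (future C11) only on work-up.

Step 11
Reactants: 12 trimethyl{[(4aS,8aR)-5,5,8a-trimethyl-3,4,4a,5,6,7,8,8a-octahydronaphthalen-2-yl]oxy}silane; 16 (R)-5-[(tert-butyldiphenylsilyl)oxy]-3-methylpentanal
Product: 17 (4aS,8aR)-1-{(3R)-5-[(tert-butyldiphenylsilyl)oxy]-1-hydroxy-3-methylpentyl}-5,5,8a-trimethyloctahydronaphthalen-2(1H)-one (diastereomers at C9 and C11)
Conditions: BF3·OEt2 (1.1 equiv), CH2Cl2, −78 °C; aq. NaHCO3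
Reagents that add atoms: none
Why: Mukaiyama aldol addition: the BF3-activated aldehyde is attacked by the nucleophilic C9 of the silyl enol ether, forming C9–C11 regiospecifically and irreversibly, and the configurations created at C9 and C11 need no control because both are erased in steps 12 and 13.

Step 12
Reactants: 17 (4aS,8aR)-1-{(3R)-5-[(tert-butyldiphenylsilyl)oxy]-1-hydroxy-3-methylpentyl}-5,5,8a-trimethyloctahydronaphthalen-2(1H)-one
Product: 19 (1E,4aS,8aR)-1-{(3S)-5-[(tert-butyldiphenylsilyl)oxy]-3-methylpentylidene}-5,5,8a-trimethyloctahydronaphthalen-2(1H)-one, via mesylate 18 (not isolated)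
Conditions: MsCl, Et3N, CH2Cl2, 0 °C; then DBU, rt
Reagents that add atoms: none
Why: Mesylation and E1cB elimination of the β-mesyloxy ketone give the conjugated exocyclic enone (either alkene geometry serves), and migration of the double bond into the ring is impossible because C10 is quaternary.

Step 13
Reactants: 19 (1E,4aS,8aR)-1-{(3S)-5-[(tert-butyldiphenylsilyl)oxy]-3-methylpentylidene}-5,5,8a-trimethyloctahydronaphthalen-2(1H)-one
Product: 20 (1R,4aS,8aR)-1-{(3S)-5-[(tert-butyldiphenylsilyl)oxy]-3-methylpentyl}-5,5,8a-trimethyloctahydronaphthalen-2(1H)-one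
Conditions: H2 (1 atm), Pd/C (10 wt%), EtOAc, rt
Reagents that add atoms: none
Why: Heterogeneous hydrogenation of the enone C=C should deliver hydrogen to C9 from the convex α face of the cis-decalin, because ring A is folded under the β face with C1 axial on ring B, so H9 ends α and the side chain β and equatorial (9R), and the neutral conditions do not epimerise C9.

Step 14
Reactants: 20 (1R,4aS,8aR)-1-{(3S)-5-[(tert-butyldiphenylsilyl)oxy]-3-methylpentyl}-5,5,8a-trimethyloctahydronaphthalen-2(1H)-one
Product: 21 tert-butyl({(3S)-3-methyl-5-[(1S,4aS,8aR)-5,5,8a-trimethyl-2-methylidenedecahydronaphthalen-1-yl]pentyl}oxy)diphenylsilane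
Conditions: Zn, CH2Br2, TiCl4, THF, −40 → 5 °C (reagent pre-formed); then 20, CH2Cl2, rt
Reagents that add atoms: dibromomethane, BrCBr
Why: Takai–Lombardo methylenation: the gem-dimetallic CH2 reagent is non-basic, so the hindered and epimerisable C8 ketone becomes the 8(17)-alkene without loss of the C9 configuration, which a basic Wittig ylide would put at risk.

Step 15
Reactants: 21 tert-butyl({(3S)-3-methyl-5-[(1S,4aS,8aR)-5,5,8a-trimethyl-2-methylidenedecahydronaphthalen-1-yl]pentyl}oxy)diphenylsilane
Product: 22 tert-butyl({(3S)-3-methyl-5-[(1R,2R,4aS,8aR)-5,5,8a-trimethyloctahydro-1H-spiro[naphthalene-2,2'-oxiran]-1-yl]pentyl}oxy)diphenylsilane (oxirane oxygen α on C8)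
Conditions: mCPBA, NaHCO3, CH2Cl2, 0 °C
Reagents that add atoms: 3-chloroperoxybenzoic acid, OOC(=O)c1cccc(Cl)c1
Why: Prilezhaev epoxidation: the peracid should approach the exocyclic alkene from the α face, anti to the axial C1 methylene that blocks the β trajectory, placing the oxirane oxygen α on C8 (8R), cis to the C10 methyl and trans to the C9 side chain.

Step 16
Reactants: 22 the 8α,17-spiro-epoxide
Product: 23 (1R,2R,4aS,8aR)-1-{(3S)-5-[(tert-butyldiphenylsilyl)oxy]-3-methylpentyl}-2,5,5,8a-tetramethyldecahydronaphthalen-2-ol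
Conditions: LiAlH4, THF, 0 °C → rt; H2O/aq. NaOH work-up
Reagents that add atoms: none
Why: Hydride opens the 1,1-disubstituted oxirane by SN2 attack at its unhindered CH2 terminus, which turns C17 into the methyl group and leaves the tertiary 8α-alcohol with C8 unchanged.

Step 17
Reactants: 23 (1R,2R,4aS,8aR)-1-{(3S)-5-[(tert-butyldiphenylsilyl)oxy]-3-methylpentyl}-2,5,5,8a-tetramethyldecahydronaphthalen-2-ol
Product: 24 (1R,2R,4aS,8aR)-1-[(3S)-5-hydroxy-3-methylpentyl]-2,5,5,8a-tetramethyldecahydronaphthalen-2-ol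
Conditions: Bu4NF, THF, rt
Reagents that add atoms: none
Why: Fluoride-induced desilylation cleaves the Si–O bond of the primary TBDPS ether and leaves the tertiary alcohol untouched.

Step 18
Reactants: 24 (1R,2R,4aS,8aR)-1-[(3S)-5-hydroxy-3-methylpentyl]-2,5,5,8a-tetramethyldecahydronaphthalen-2-ol
Product: 25 (3S)-5-[(1R,2R,4aS,8aR)-2-hydroxy-2,5,5,8a-tetramethyldecahydronaphthalen-1-yl]-3-methylpentyl acetate
Conditions: Ac2O, pyridine, CH2Cl2, 0 °C → rt
Reagents that add atoms: acetic anhydride, CC(=O)OC(C)=O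
Why: Acylation with acetic anhydride in pyridine without a nucleophilic catalyst should esterify only the primary C15 alcohol, the hindered tertiary C8 alcohol being inert under these conditions.

**Compound list**

1 | 4,4-dimethylcyclohex-2-en-1-one | CC1(C)C=CC(=O)CC1 | starting material
2 | but-3-en-1-ylmagnesium bromide | C=CCC[Mg]Br | starting material
3 | bromomagnesium (3R)-3-(but-3-en-1-yl)-4,4-dimethylcyclohex-1-en-1-olate | C=CCC[C@@H]1C=C(O[Mg]Br)CCC1(C)C | intermediate
4 | (3R)-3-(but-3-en-1-yl)-2,4,4-trimethylcyclohexan-1-one (C2 epimers) | C=CCC[C@@H]1C(C)C(=O)CCC1(C)C | intermediate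
5 | (3S)-3-(but-3-en-1-yl)-2,4,4-trimethylcyclohex-1-en-1-yl trifluoromethanesulfonate | C=CCC[C@@H]1C(C)=C(OS(=O)(=O)C(F)(F)F)CCC1(C)C | intermediate
6 | (6S)-6-(but-3-en-1-yl)-1,5,5-trimethylcyclohex-1-ene | C=CCC[C@@H]1C(C)=CCCC1(C)C | intermediate
7 | (S)-4-(2,6,6-trimethylcyclohex-2-en-1-yl)butan-2-one | CC(=O)CC[C@@H]1C(C)=CCCC1(C)C | intermediate
8 | (S)-1,1,1-trifluoro-6-(2,6,6-trimethylcyclohex-2-en-1-yl)hexane-2,4-dione | O=C(CC(=O)CC[C@@H]1C(C)=CCCC1(C)C)C(F)(F)F | intermediate
9 | (S)-1-diazo-4-(2,6,6-trimethylcyclohex-2-en-1-yl)butan-2-one | [N-]=[N+]=CC(=O)CC[C@@H]1C(C)=CCCC1(C)C | intermediate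
10 | (1R,2R,6S,10S)-1,7,7-trimethyltricyclo[4.4.0.0^{2,10}]decan-3-one | O=C1CC[C@H]2C(C)(C)CC[C@H]3[C@@H]1[C@@]23C | intermediate
11 | lithium (4aS,8aR)-5,5,8a-trimethyl-3,4,4a,5,6,7,8,8a-octahydronaphthalen-2-olate | [Li]OC1=C[C@]2(C)CCCC(C)(C)[C@@H]2CC1 | intermediate
12 | trimethyl{[(4aS,8aR)-5,5,8a-trimethyl-3,4,4a,5,6,7,8,8a-octahydronaphthalen-2-yl]oxy}silane | C[Si](C)(C)OC1=C[C@]2(C)CCCC(C)(C)[C@@H]2CC1 | intermediate
13 | methyl hydrogen (R)-3-methylglutarate | OC(=O)C[C@@H](C)CC(=O)OC | starting material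
14 | methyl (R)-5-hydroxy-3-methylpentanoate | OCC[C@@H](C)CC(=O)OC | intermediate
15 | methyl (R)-5-[(tert-butyldiphenylsilyl)oxy]-3-methylpentanoate | CC(C)(C)[Si](OCC[C@@H](C)CC(=O)OC)(c1ccccc1)c1ccccc1 | intermediate
16 | (R)-5-[(tert-butyldiphenylsilyl)oxy]-3-methylpentanal | CC(C)(C)[Si](OCC[C@@H](C)CC=O)(c1ccccc1)c1ccccc1 | intermediate
17 | (4aS,8aR)-1-{(3R)-5-[(tert-butyldiphenylsilyl)oxy]-1-hydroxy-3-methylpentyl}-5,5,8a-trimethyloctahydronaphthalen-2(1H)-one (diastereomers at C9 and C11) | CC(C)(C)[Si](OCC[C@@H](C)CC(O)C1[C@]2(C)CCCC(C)(C)[C@@H]2CCC1=O)(c1ccccc1)c1ccccc1 | intermediate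
18 | (3R)-5-[(tert-butyldiphenylsilyl)oxy]-3-methyl-1-[(4aS,8aR)-5,5,8a-trimethyl-2-oxodecahydronaphthalen-1-yl]pentyl methanesulfonate (diastereomers) | CC(C)(C)[Si](OCC[C@@H](C)CC(OS(C)(=O)=O)C1[C@]2(C)CCCC(C)(C)[C@@H]2CCC1=O)(c1ccccc1)c1ccccc1 | intermediate
19 | (1E,4aS,8aR)-1-{(3S)-5-[(tert-butyldiphenylsilyl)oxy]-3-methylpentylidene}-5,5,8a-trimethyloctahydronaphthalen-2(1H)-one | CC(C)(C)[Si](OCC[C@@H](C)C/C=C1\[C@]2(C)CCCC(C)(C)[C@@H]2CCC1=O)(c1ccccc1)c1ccccc1 | intermediate
20 | (1R,4aS,8aR)-1-{(3S)-5-[(tert-butyldiphenylsilyl)oxy]-3-methylpentyl}-5,5,8a-trimethyloctahydronaphthalen-2(1H)-one | CC(C)(C)[Si](OCC[C@@H](C)CC[C@@H]1[C@]2(C)CCCC(C)(C)[C@@H]2CCC1=O)(c1ccccc1)c1ccccc1 | intermediate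
21 | tert-butyl({(3S)-3-methyl-5-[(1S,4aS,8aR)-5,5,8a-trimethyl-2-methylidenedecahydronaphthalen-1-yl]pentyl}oxy)diphenylsilane | CC(C)(C)[Si](OCC[C@@H](C)CC[C@@H]1[C@]2(C)CCCC(C)(C)[C@@H]2CCC1=C)(c1ccccc1)c1ccccc1 | intermediate
22 | tert-butyl({(3S)-3-methyl-5-[(1R,2R,4aS,8aR)-5,5,8a-trimethyloctahydro-1H-spiro[naphthalene-2,2'-oxiran]-1-yl]pentyl}oxy)diphenylsilane | CC(C)(C)[Si](OCC[C@@H](C)CC[C@@H]1[C@]2(C)CCCC(C)(C)[C@@H]2CC[C@]13CO3)(c1ccccc1)c1ccccc1 | intermediate
23 | (1R,2R,4aS,8aR)-1-{(3S)-5-[(tert-butyldiphenylsilyl)oxy]-3-methylpentyl}-2,5,5,8a-tetramethyldecahydronaphthalen-2-ol | CC(C)(C)[Si](OCC[C@@H](C)CC[C@@H]1[C@]2(C)CCCC(C)(C)[C@@H]2CC[C@@]1(C)O)(c1ccccc1)c1ccccc1 | intermediate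
24 | (1R,2R,4aS,8aR)-1-[(3S)-5-hydroxy-3-methylpentyl]-2,5,5,8a-tetramethyldecahydronaphthalen-2-ol | OCC[C@@H](C)CC[C@@H]1[C@]2(C)CCCC(C)(C)[C@@H]2CC[C@@]1(C)O | intermediate
25 | (3S)-5-[(1R,2R,4aS,8aR)-2-hydroxy-2,5,5,8a-tetramethyldecahydronaphthalen-1-yl]-3-methylpentyl acetate | CC(=O)OCC[C@@H](C)CC[C@@H]1[C@]2(C)CCCC(C)(C)[C@@H]2CC[C@@]1(C)O | target

**Count and risks**

Total step count: 18. Longest linear sequence: 15 (steps 1–7 and 11–18); the aldehyde branch is 3 steps (8–10).

Steps most likely to fail: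

Step 1. The hindered γ,γ-disubstituted enone may give insufficient enantioselectivity in the copper-catalysed Grignard addition, or the magnesium enolate may be methylated sluggishly or more than once. The fallback sets out from 1 and takes the chirality from a reagent-controlled reduction followed by 1,3-chirality transfer. α-Iodination of 1 (I2, pyridine, CH2Cl2) should give 2-iodo-4,4-dimethylcyclohex-2-en-1-one F1. Suzuki methylation (MeB(OH)2, PdCl2(dppf), K3PO4) should give 2,4,4-trimethylcyclohex-2-en-1-one F2. Corey–Bakshi–Shibata reduction with (R)-2-methyl-CBS-oxazaborolidine and BH3·SMe2 should give (S)-2,4,4-trimethylcyclohex-2-en-1-ol F3, which is esterified (picolinic acid, DCC, DMAP) to (S)-2,4,4-trimethylcyclohex-2-en-1-yl pyridine-2-carboxylate F4. Anti-SN2′ substitution of F4 with 2 and CuBr·SMe2 in THF should place the butenyl group on C5 with the methyl and the C1=C10 alkene already in position. The fallback comes back to the route at 6 and so bypasses steps 2 and 3 as well.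

Step 2. Proton loss toward the CH2 side would give the less substituted enol triflate and, after reduction, the wrong alkene isomer. The fallback sets out from the magnesium enolate 3 and makes the tetrasubstituted enolate regiospecifically. Enolate 3 is trapped with Eschenmoser's salt (CH2=NMe2+ I−) instead of MeI to give (3R)-3-(but-3-en-1-yl)-2-[(dimethylamino)methyl]-4,4-dimethylcyclohexan-1-one F5. Quaternisation with MeI and elimination with NaHCO3 give (3S)-3-(but-3-en-1-yl)-4,4-dimethyl-2-methylidenecyclohexan-1-one F6. Conjugate reduction of F6 with LiBH(sBu)3 in THF at −78 °C delivers hydride to the exocyclic CH2, and the resulting enolate is trapped with PhNTf2. The fallback comes back to the route at 5.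

Step 13. Hydrogen may be delivered to C9 from the β face, giving poor or reversed facial selectivity. If the β face is the more accessible one, the aldehyde will have entered from that face in step 11, and the aldol 17 then already carries the side chain β on C9. The fallback therefore sets out from 17 and keeps C9 instead of erasing it. The C11 hydroxyl is converted (PhOC(S)Cl, pyridine, CH2Cl2) into the O-phenyl thionocarbonate of 17 F7. Barton–McCombie deoxygenation (Bu3SnH, AIBN, toluene, 80 °C) then removes the C11 oxygen without touching C9. The fallback comes back to the route at 20.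

Further compounds
F1 | step 1 | 2-iodo-4,4-dimethylcyclohex-2-en-1-one | CC1(C)C=C(I)C(=O)CC1
F2 | step 1 | 2,4,4-trimethylcyclohex-2-en-1-one | CC1=CC(C)(C)CCC1=O
F3 | step 1 | (S)-2,4,4-trimethylcyclohex-2-en-1-ol | CC1=CC(C)(C)CC[C@@H]1O
F4 | step 1 | (S)-2,4,4-trimethylcyclohex-2-en-1-yl pyridine-2-carboxylate | CC1=CC(C)(C)CC[C@@H]1OC(=O)c1ccccn1
F5 | step 2 | (3R)-3-(but-3-en-1-yl)-2-[(dimethylamino)methyl]-4,4-dimethylcyclohexan-1-one | C=CCC[C@@H]1C(CN(C)C)C(=O)CCC1(C)C
F6 | step 2 | (3S)-3-(but-3-en-1-yl)-4,4-dimethyl-2-methylidenecyclohexan-1-one | C=CCC[C@@H]1C(=C)C(=O)CCC1(C)C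
F7 | step 13 | O-phenyl thionocarbonate of 17 (side chain β on C9; ring 1S,4aS,8aR, chain 3R) | CC(C)(C)[Si](OCC[C@@H](C)CC(OC(=S)Oc1ccccc1)[C@@H]1[C@]2(C)CCCC(C)(C)[C@@H]2CCC1=O)(c1ccccc1)c1ccccc1
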